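In the closed vessel I took the substrate to open and the open intermediate to go to the second nucleophile or the first, so I followed the rate of one capture over the other.

in all of them: substrate 0.22 M

| run | first nucleophile | second nucleophile | capture agent | remark | time |
|---|---|---|---|---|---|
| blue | 0.88 M | 0.44 M | 0.022 M | run made earlier |  |
| teal | 0.88 M | 0.99 M | 0.022 M | run made earlier |  |
| flask | 0.880 M | 0.660 M | 0.0220 M |  | 15 min |

| run | time / min | other capture product / % | target / % | substrate / % |
|---|---|---|---|---|
| blue | 1.50 | 28.4 | 23.4 | 46.7 |
| blue | 5.00 | 46.4 | 32.8 | 7.4 |
| blue | 8.00 | 49.5 | 28.0 | 0.8 |
| blue | 12.0 | 48.6 | 19.1 | 0 |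
| blue | 20.0 | 51.0 | 9.7 | 0 |
| teal | 1.50 | 38.7 | 14.8 | 44.5 |
| teal | 5.00 | 66.0 | 18.0 | 6.1 |
| teal | 8.00 | 67.9 | 16.1 | 1.0 |
| teal | 12.0 | 70.6 | 10.3 | 1.8 |
| teal | 20.0 | 69.4 | 6.1 | 0.3 |

(scatter of a reading: 1 percentage point)

- the analysis behind the earlier runs scatters by 1 percentage point, standard deviation
- candidate steps: first nucleophile + target -> over-reaction product; substrate <-> open intermediate; open intermediate + capture agent -> trapped intermediate; open intermediate -> side product; second nucleophile + open intermediate -> other capture product; first nucleophile + open intermediate -> target

- share of other capture product in other capture product plus target at 4.0 s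
- share of other capture product in other capture product plus target at 15 min
- which of other capture product and target there is more of at 15 min

Late readings held other capture product near 49.7% in blue and 69.3% in teal, and I counted the remainder as target made, setting the side product and the trapped intermediate aside. Dividing out the mean fraction of each nucleophile's charge left during capture gave:

blue 2.11, teal 2.09

I carried their mean, the selectivity factor: the second nucleophile's capture rate over the first's at equal concentrations, 2.10.

In the flask the rates start at this ratio:

1.58 to one, a share of 61.2%

At that share, capture spends 0.204 of the second nucleophile's charge and 0.0970 of the first's. Each rate therefore runs on average at a mean fraction of its start: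

second 0.898, first 0.951, ratio 1.49

By my estimate that puts other capture product in the flask at 59.8%. The target read as falling at 0.0846 min⁻¹ in the runs, and substrate at 0.547 min⁻¹, so I took target in the flask as made on average at 1.83 min:

target left 13.2%, share 81.9%

By this reckoning other capture product leads target in the flask at 15 min.

The forecast gave 63% (59% to 67%), a little above my start share, and 83% (80% to 86%), a little above my 81.9%, with other capture product ahead, holding that “opening is rate-limiting and independent of the second nucleophile”.

The flask gave 61.8% at 4.0 s and 84.1% at 15 min, with 60.1% other capture product and 11.4% target at that later time.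

    first nucleophile + target → over-reaction product (k = 0.00210 M⁻¹ s⁻¹)
    substrate ⇌ open intermediate (K = 0.0790, k = 0.00880 s⁻¹)
    open intermediate + capture agent → trapped intermediate (k = 0.0450 M⁻¹ s⁻¹)
    open intermediate → side product (k = 0.0570 s⁻¹)
    second nucleophile + open intermediate → other capture product (k = 8.40 M⁻¹ s⁻¹)
    first nucleophile + open intermediate → target (k = 3.90 M⁻¹ s⁻¹)

The start ratio from 2.10 had given 61.2%. For the neighbour charged with 0.26 M of second nucleophile it gave 38.3% at 4.0 s, and that flask stood at 38.9%. At 1.33 min the flask made target 5.45 times as fast as it used it up. At 15.0 min the first nucleophile went into making target at 0.0079 of its rate into over-reaction product, which stood at 27.7%.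

The data are simulated for an exercise, noise included.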